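**Retrosynthetic overview**

- Numbering: chain C1 (carboxyl) to C9; furan O1' to C5' (chain on C3', arene on C5'); arene C1'' (on the furan) to C6'' (oxygen on C2'' and C5'').
- The plan rests on the arene C1''–C6'': a 1,4-dioxygenated benzene with a single ortho substituent (furan C5' on C1''), the pattern a chromium alkenylcarbene/alkyne/CO benzannulation lays down around a terminal alkyne. Target ⇒ quinone ⇒ 4-methoxyphenyl silyl ether ⇒ 5'-ethynylfuran 11 + β-silylvinyl(methoxy)carbene complex 17 (bonds C5''–C6'', C1''–C2'', C2''–C3'').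
- Alkyne 11 ⇒ 5'-formylfuran (Seyferth–Gilbert) ⇒ C7 aldehyde (Wittig, C7=C8) ⇒ enal 4 + 3-furylboronate 7 (rhodium-catalysed asymmetric 1,4-addition sets C5). C3 is bought in (R)-methyl hydrogen 3-methylglutarate.
- Ring order: the furan ring is purchased (4-bromofuran-2-carbaldehyde); the benzene ring is the only ring made, and it is made last, in step 12.

Key step: step 12

Remark 1: (R)-methyl hydrogen 3-methylglutarate 1 is taken as purchased (the hemiester of enzymatic desymmetrisation of the dimethyl ester or of alkaloid-catalysed methanolysis of 3-methylglutaric anhydride); its enantiomeric purity should be checked before use.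

Remark 2: step 6 needs the antipode of the diene ligand that places the furyl group on the Si face of C5; it is written as the (1R,4R) ligand, and its mirror image is to be taken if a test run shows the opposite sense.

**Route**

Step 1
Reactants: 1 (3R)-5-methoxy-3-methyl-5-oxopentanoic acid
Product: 2 methyl (3R)-5-hydroxy-3-methylpentanoate
Conditions: BH3·SMe2 (1.1 equiv), THF, 0 °C to rt; MeOH quench
Reagents that add atoms: none
Why: Chemoselective borane reduction of a carboxylic acid in the presence of an ester (via the acyloxyborane) should convert only the acid arm to CH2OH and leaves C3 untouched.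

Step 2
Reactants: 2 methyl (3R)-5-hydroxy-3-methylpentanoate
Product: 3 methyl (3R)-3-methyl-5-oxopentanoate
Conditions: (COCl)2, DMSO, CH2Cl2, −78 °C; Et3N, −78 °C to 0 °C
Reagents that add atoms: none
Why: Swern oxidation is cold, fast and basic at the end, so the primary alcohol should reach the aldehyde without acid-promoted lactonisation onto the ester; C3 is not alpha to either carbonyl and cannot epimerise.

Step 3
Reactants: 3 methyl (3R)-3-methyl-5-oxopentanoate
Product: 4 methyl (3R,5E)-3-methyl-7-oxohept-5-enoate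
Conditions: Ph3P=CHCHO (1.05 equiv), toluene, 80 °C
Reagents that add atoms: (triphenylphosphoranylidene)acetaldehyde, O=CC=P(c1ccccc1)(c1ccccc1)c1ccccc1
Why: Wittig olefination with the stabilised formylmethylene ylide should give the E-enal, and the near-stoichiometric ylide limits a second homologation of the product.

Step 4
Reactants: 5 4-bromofuran-2-carbaldehyde
Product: 6 2-(4-bromofuran-2-yl)-1,3-dioxolane
Conditions: ethylene glycol (3 equiv), p-TsOH·H2O (cat.), toluene, reflux, Dean–Stark
Reagents that add atoms: ethylene glycol, OCCO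
Why: Acid-catalysed acetalisation with azeotropic removal of water masks the formyl group, which would otherwise compete in the rhodium step and in the later Wittig reaction.

Step 5
Reactants: 6 2-(4-bromofuran-2-yl)-1,3-dioxolane
Product: 7 2-[5-(1,3-dioxolan-2-yl)furan-3-yl]-4,4,5,5-tetramethyl-1,3,2-dioxaborolane
Conditions: B2pin2 (1.1 equiv), PdCl2(dppf) (3 mol%), KOAc (3 equiv), 1,4-dioxane, 85 °C
Reagents that add atoms: bis(pinacolato)diboron, CC1(C)OB(OC1(C)C)B1OC(C)(C)C(C)(C)O1
Why: Miyaura borylation of the heteroaryl bromide runs under weakly basic, anhydrous conditions that the acetal tolerates, and a 3-furylboronate is far less prone to protodeboronation than a 2-furyl one.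

Step 6
Reactants: 4 methyl (3R,5E)-3-methyl-7-oxohept-5-enoate; 7 2-[5-(1,3-dioxolan-2-yl)furan-3-yl]-4,4,5,5-tetramethyl-1,3,2-dioxaborolane
Product: 8 methyl (3R,5S)-5-[5-(1,3-dioxolan-2-yl)furan-3-yl]-3-methyl-7-oxoheptanoate
Conditions: 7 (1.5 equiv), [RhCl(C2H4)2]2 (2.5 mol%), (1R,4R)-2,5-diphenylbicyclo[2.2.2]octa-2,5-diene (5.5 mol%), KOH (0.3 equiv), 1,4-dioxane/H2O 10:1, 35 °C
Reagents that add atoms: none
Why: Hayashi–Miyaura 1,4-addition: the boronate, opened by aqueous hydroxide, transmetalates to monovalent rhodium and the furyl–rhodium species inserts the enal C5=C6 bond; the chiral diene ligand should keep the reaction 1,4-selective on an enal and sets C5 (5S) by delivering the furyl group to the Si face of C5, the remote C3 centre exerting little bias.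

Step 7
Reactants: 8 methyl (3R,5S)-5-[5-(1,3-dioxolan-2-yl)furan-3-yl]-3-methyl-7-oxoheptanoate
Product: 9 methyl (3R,5S)-5-[5-(1,3-dioxolan-2-yl)furan-3-yl]-3,8-dimethylnon-7-enoate
Conditions: i-PrPPh3I (1.3 equiv), NaHMDS (1.25 equiv), THF, 0 °C; then 8, −78 °C to 0 °C
Reagents that add atoms: isopropyltriphenylphosphonium iodide, CC(C)[P+](c1ccccc1)(c1ccccc1)c1ccccc1.[I-]
Why: Wittig olefination with the non-stabilised isopropylidene ylide builds C7=C8 with no geometric issue; the aldehyde reacts far faster than the methyl ester, and C5 is beta to the carbonyl and cannot epimerise.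

Step 8
Reactants: 9 methyl (3R,5S)-5-[5-(1,3-dioxolan-2-yl)furan-3-yl]-3,8-dimethylnon-7-enoate
Product: 10 methyl (3R,5S)-5-(5-formylfuran-3-yl)-3,8-dimethylnon-7-enoate
Conditions: PPTS (0.2 equiv), acetone/H2O 9:1, 45 °C
Reagents that add atoms: water, O
Why: Mild acid-catalysed acetal hydrolysis should free the furfural-type aldehyde under conditions too weak to hydrate the trisubstituted alkene or open the furan.

Step 9
Reactants: 10 methyl (3R,5S)-5-(5-formylfuran-3-yl)-3,8-dimethylnon-7-enoate
Product: 11 methyl (3R,5S)-5-(5-ethynylfuran-3-yl)-3,8-dimethylnon-7-enoate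
Conditions: dimethyl (1-diazo-2-oxopropyl)phosphonate (1.3 equiv), K2CO3 (2 equiv), MeOH, 0 °C to rt
Reagents that add atoms: dimethyl (1-diazo-2-oxopropyl)phosphonate, CC(=O)C(=[N+]=[N-])P(=O)(OC)OC
Why: Seyferth–Gilbert homologation in its Ohira–Bestmann form converts a non-enolisable heteroaryl aldehyde into the terminal alkyne under K2CO3/MeOH, in which the methyl ester can only exchange with itself.

Step 10
Reactants: 12 tert-butyldimethylsilylacetylene
Product: 13 (E)-tert-butyldimethyl[2-(tributylstannyl)ethenyl]silane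
Conditions: Bu3SnH (1.05 equiv), AIBN (5 mol%), neat, 85 °C
Reagents that add atoms: tributyltin hydride, CCCC[SnH](CCCC)CCCC
Why: Radical-chain hydrostannation of a terminal silylalkyne places tin on the terminal carbon and, under equilibrating conditions, should give the E isomer.

Step 11
Reactants: 13 (E)-tert-butyldimethyl[2-(tributylstannyl)ethenyl]silane; 14 chromium hexacarbonyl
Product: 17 pentacarbonyl[(2E)-3-(tert-butyldimethylsilyl)-1-methoxyprop-2-en-1-ylidene]chromium, via (E)-2-(tert-butyldimethylsilyl)vinyllithium 15 (not isolated), via lithium acylchromate 16 (not isolated)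
Conditions: n-BuLi (1.0 equiv), THF, −78 °C to −40 °C; Cr(CO)6 (1.0 equiv), Et2O, 0 °C to rt; solvent swap; MeOTf (1.3 equiv), CH2Cl2, 0 °C
Reagents that add atoms: methyl trifluoromethanesulfonate, COS(=O)(=O)C(F)(F)F
Why: Fischer carbene synthesis: tin–lithium exchange gives the vinyllithium with retention of the E geometry, its addition to a CO ligand of Cr(CO)6 gives the acylchromate, and the hard electrophile MeOTf methylates on oxygen.

Step 12
Reactants: 11 methyl (3R,5S)-5-(5-ethynylfuran-3-yl)-3,8-dimethylnon-7-enoate; 17 pentacarbonyl[(2E)-3-(tert-butyldimethylsilyl)-1-methoxyprop-2-en-1-ylidene]chromium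
Product: 20 methyl (3R,5S)-5-{5-[2-(tert-butyldimethylsilyloxy)-5-methoxyphenyl]furan-3-yl}-3,8-dimethylnon-7-enoate, via silylcyclohexadienone 18 (not isolated), via arene tricarbonylchromium complex 19 (not isolated)
Conditions: 17 (1.3 equiv), THF (0.1 M), 50 °C, Ar; then air, EtOAc, rt
Reagents that add atoms: none
Why: Thermal loss of one CO from the zerovalent chromium complex 17 opens a site for the terminal alkyne of 11, which inserts with its CH carbon bonding to the carbene carbon (C5''–C6''); CO insertion into the resulting vinylcarbene gives a dienylketene (C1''–C2''), and thermal disrotatory 6π-electrocyclisation closes the six-membered carbocycle through the C2''–C3'' bond to give cyclohexadienone 18. A 1,3-shift of silicon from C3'' to the carbonyl oxygen then aromatises the ring as the aryl silyl ether, held as its Cr(CO)3 complex 19 until air releases 20. The closest known reaction is the Dötz benzannulation of alkenyl(alkoxy)carbene chromium complexes with terminal alkynes in its trans-β-silylvinyl variant, where carbon-to-oxygen silyl migration replaces the usual tautomerisation. No lasting stereocentre is created (the sp3 centre C3'' of 18 disappears on aromatisation), and C3 and C5 are remote from the reacting atoms. The step needs regioselective insertion, which the steric difference between H and the furyl group on the alkyne should secure by placing the furan next to the CO-derived carbon C2'' (ortho to silyloxy, meta to methoxy); it also needs silyl rather than hydrogen migration, which the bulky tert-butyldimethylsilyl group should favour, while the ester and the remote trisubstituted alkene have no easy path to the metal.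

Step 13
Reactants: 20 methyl (3R,5S)-5-{5-[2-(tert-butyldimethylsilyloxy)-5-methoxyphenyl]furan-3-yl}-3,8-dimethylnon-7-enoate
Product: 21 (3R,5S)-5-[5-(2-hydroxy-5-methoxyphenyl)furan-3-yl]-3,8-dimethylnon-7-enoic acid
Conditions: LiOH·H2O (5 equiv), THF/MeOH/H2O 3:1:1 (degassed), rt; 1 M HCl to pH 3
Reagents that add atoms: lithium hydroxide, [Li+].[OH-]
Why: Saponification of the methyl ester and hydroxide attack at silicon of the base-labile aryl silyl ether should occur in the same pot, and doing the basic step before the hydroquinone exists avoids exposing it to base and air.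

Step 14
Reactants: 21 (3R,5S)-5-[5-(2-hydroxy-5-methoxyphenyl)furan-3-yl]-3,8-dimethylnon-7-enoic acid
Product: 22 (3R,5S)-5-[5-(3,6-dioxocyclohexa-1,4-dien-1-yl)furan-3-yl]-3,8-dimethylnon-7-enoic acid
Conditions: PhI(OAc)2 (1.1 equiv), MeCN/H2O 2:1, 0 °C
Reagents that add atoms: water, O
Why: Hypervalent-iodine oxidative dearomatisation of a 4-methoxyphenol: ligand exchange at iodine on the phenol oxygen, water attack at the methoxy-bearing para carbon C5'' and loss of methanol from the hemiketal should give the p-quinone, the reagent being selective for the phenol over the alkene.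

Step 15
Reactants: 22 (3R,5S)-5-[5-(3,6-dioxocyclohexa-1,4-dien-1-yl)furan-3-yl]-3,8-dimethylnon-7-enoic acid
Product: 23 (3R,5S)-5-[5-(2,5-dihydroxyphenyl)furan-3-yl]-3,8-dimethylnon-7-enoic acid (CNP0531232.1)
Conditions: Na2S2O4 (3 equiv), EtOAc/H2O, rt, Ar
Reagents that add atoms: none
Why: Two-electron dithionite reduction of a p-quinone to the hydroquinone is fast in a two-phase system and touches neither the alkene, the furan nor the acid.

**Compound list**

1 | (3R)-5-methoxy-3-methyl-5-oxopentanoic acid [(R)-methyl hydrogen 3-methylglutarate] | OC(=O)C[C@@H](C)CC(=O)OC | starting material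
2 | methyl (3R)-5-hydroxy-3-methylpentanoate | OCC[C@@H](C)CC(=O)OC | intermediate
3 | methyl (3R)-3-methyl-5-oxopentanoate | O=CC[C@@H](C)CC(=O)OC | intermediate
4 | methyl (3R,5E)-3-methyl-7-oxohept-5-enoate | O=C/C=C/C[C@@H](C)CC(=O)OC | intermediate
5 | 4-bromofuran-2-carbaldehyde | O=Cc1cc(Br)co1 | starting material
6 | 2-(4-bromofuran-2-yl)-1,3-dioxolane | Brc1coc(C2OCCO2)c1 | intermediate
7 | 2-[5-(1,3-dioxolan-2-yl)furan-3-yl]-4,4,5,5-tetramethyl-1,3,2-dioxaborolane | CC1(C)OB(c2coc(C3OCCO3)c2)OC1(C)C | intermediate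
8 | methyl (3R,5S)-5-[5-(1,3-dioxolan-2-yl)furan-3-yl]-3-methyl-7-oxoheptanoate | O=CC[C@H](C[C@@H](C)CC(=O)OC)c1coc(C2OCCO2)c1 | intermediate
9 | methyl (3R,5S)-5-[5-(1,3-dioxolan-2-yl)furan-3-yl]-3,8-dimethylnon-7-enoate | CC(C)=CC[C@H](C[C@@H](C)CC(=O)OC)c1coc(C2OCCO2)c1 | intermediate
10 | methyl (3R,5S)-5-(5-formylfuran-3-yl)-3,8-dimethylnon-7-enoate | CC(C)=CC[C@H](C[C@@H](C)CC(=O)OC)c1coc(C=O)c1 | intermediate
11 | methyl (3R,5S)-5-(5-ethynylfuran-3-yl)-3,8-dimethylnon-7-enoate | CC(C)=CC[C@H](C[C@@H](C)CC(=O)OC)c1coc(C#C)c1 | intermediate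
12 | tert-butyldimethylsilylacetylene | C#C[Si](C)(C)C(C)(C)C | starting material
13 | (E)-tert-butyldimethyl[2-(tributylstannyl)ethenyl]silane | CCCC[Sn](CCCC)(CCCC)/C=C/[Si](C)(C)C(C)(C)C | intermediate
14 | chromium hexacarbonyl | [Cr].[C-]#[O+].[C-]#[O+].[C-]#[O+].[C-]#[O+].[C-]#[O+].[C-]#[O+] | starting material
15 | (E)-2-(tert-butyldimethylsilyl)vinyllithium | [Li]/C=C/[Si](C)(C)C(C)(C)C | intermediate
16 | lithium pentacarbonyl[(2E)-3-(tert-butyldimethylsilyl)-1-oxidoprop-2-en-1-ylidene]chromate (lithium acylchromate) | [Li+].[O-]C(/C=C/[Si](C)(C)C(C)(C)C)=[Cr](=C=O)(=C=O)(=C=O)(=C=O)=C=O | intermediate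
17 | pentacarbonyl[(2E)-3-(tert-butyldimethylsilyl)-1-methoxyprop-2-en-1-ylidene]chromium | COC(/C=C/[Si](C)(C)C(C)(C)C)=[Cr](=C=O)(=C=O)(=C=O)(=C=O)=C=O | intermediate
18 | methyl (3R,5S)-5-{5-[5-(tert-butyldimethylsilyl)-3-methoxy-6-oxocyclohexa-1,3-dien-1-yl]furan-3-yl}-3,8-dimethylnon-7-enoate (chromium-bound; ring sp3 centre unassigned) | CC(C)=CC[C@H](C[C@@H](C)CC(=O)OC)c1coc(C2=CC(OC)=CC([Si](C)(C)C(C)(C)C)C2=O)c1 | intermediate
19 | tricarbonylchromium η6-arene complex of 20 (π-bond written as a dot) | CC(C)=CC[C@H](C[C@@H](C)CC(=O)OC)c1coc(-c2cc(OC)ccc2O[Si](C)(C)C(C)(C)C)c1.[Cr](=C=O)(=C=O)=C=O | intermediate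
20 | methyl (3R,5S)-5-{5-[2-(tert-butyldimethylsilyloxy)-5-methoxyphenyl]furan-3-yl}-3,8-dimethylnon-7-enoate | CC(C)=CC[C@H](C[C@@H](C)CC(=O)OC)c1coc(-c2cc(OC)ccc2O[Si](C)(C)C(C)(C)C)c1 | intermediate
21 | (3R,5S)-5-[5-(2-hydroxy-5-methoxyphenyl)furan-3-yl]-3,8-dimethylnon-7-enoic acid | CC(C)=CC[C@H](C[C@@H](C)CC(=O)O)c1coc(-c2cc(OC)ccc2O)c1 | intermediate
22 | (3R,5S)-5-[5-(3,6-dioxocyclohexa-1,4-dien-1-yl)furan-3-yl]-3,8-dimethylnon-7-enoic acid | CC(C)=CC[C@H](C[C@@H](C)CC(=O)O)c1coc(C2=CC(=O)C=CC2=O)c1 | intermediate
23 | (3R,5S)-5-[5-(2,5-dihydroxyphenyl)furan-3-yl]-3,8-dimethylnon-7-enoic acid | CC(C)=CC[C@H](C[C@@H](C)CC(=O)O)c1coc(-c2cc(O)ccc2O)c1 | target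

**Step count**

Total: 15 steps. Longest linear sequence: 11 steps (1, 2, 3, 6, 7, 8, 9, 12, 13, 14, 15).

**Steps most likely to fail**

1. Step 12 (benzannulation). After alkyne insertion the intermediate may leave the CO-insertion path (cyclopentannulation or two-alkyne products), the ethynylfuran may oligomerise at the metal, or hydrogen may migrate in place of silicon.
Fallback: the arene is bought and joined by cross-coupling; the path sets out from enal 4 and returns at 20. Enal 4 is treated under the conditions of step 6 with furan-3-ylboronic acid to give methyl (3R,5S)-5-(furan-3-yl)-3-methyl-7-oxoheptanoate F1. Wittig olefination as in step 7 gives methyl (3R,5S)-5-(furan-3-yl)-3,8-dimethylnon-7-enoate F2. Sterically directed iridium-catalysed C–H borylation ([Ir(OMe)(cod)]2, 4,4'-di-tert-butyl-2,2'-bipyridine, B2pin2, THF, 50 °C) should occur at C5', the α-position remote from the branched chain, to give methyl (3R,5S)-3,8-dimethyl-5-[5-(4,4,5,5-tetramethyl-1,3,2-dioxaborolan-2-yl)furan-3-yl]non-7-enoate F3. Suzuki–Miyaura coupling (PdCl2(dppf), K3PO4, dioxane/H2O, 60 °C) with (2-bromo-4-methoxyphenoxy)(tert-butyl)dimethylsilane F4 (from 2-bromo-4-methoxyphenol, TBSCl, imidazole, DMF) gives 20. Any desilylated phenol is carried into step 13, which removes the silyl group anyway.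

2. Step 6 (rhodium-catalysed 1,4-addition). Possible failures are 1,2-addition to the aldehyde, protodeboronation of the furylboronate before transmetalation, base-promoted aldol condensation of the product aldehyde, or insufficient facial selectivity at C5.
Fallback: the acceptor is changed to an amide and the aldehyde is released afterwards; the path sets out from aldehyde 3 and returns at 8. Horner–Wadsworth–Emmons olefination of 3 with diethyl {2-[methoxy(methyl)amino]-2-oxoethyl}phosphonate (NaH, THF, 0 °C) gives methyl (3R,5E)-7-[methoxy(methyl)amino]-3-methyl-7-oxohept-5-enoate F5. Rhodium/chiral-diene 1,4-addition of boronate 7, with no aldehyde present to suffer 1,2-addition or aldol reaction, gives methyl (3R,5S)-5-[5-(1,3-dioxolan-2-yl)furan-3-yl]-7-[methoxy(methyl)amino]-3-methyl-7-oxoheptanoate F6. Chemoselective reduction of the amide in the presence of the ester with Cp2Zr(H)Cl (THF, rt) gives aldehyde 8.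

3. Step 14 (oxidative demethylation). Oxidation may not stay on the phenol: the electron-rich furan may be attacked, or nucleophiles may add to the furyl quinone as it forms.
Fallback: non-oxidative, nucleophilic O-demethylation; the path sets out from 21 and returns at 23, bypassing 22. Heating 21 with excess sodium ethanethiolate in DMF at 130 °C under argon (SN2 at the methyl group), then acidifying under argon, gives 23 directly; no new compound arises (F0).

**Further compounds**

F1 | step 12 | methyl (3R,5S)-5-(furan-3-yl)-3-methyl-7-oxoheptanoate | O=CC[C@H](C[C@@H](C)CC(=O)OC)c1ccoc1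
F2 | step 12 | methyl (3R,5S)-5-(furan-3-yl)-3,8-dimethylnon-7-enoate | CC(C)=CC[C@H](C[C@@H](C)CC(=O)OC)c1ccoc1
F3 | step 12 | methyl (3R,5S)-3,8-dimethyl-5-[5-(4,4,5,5-tetramethyl-1,3,2-dioxaborolan-2-yl)furan-3-yl]non-7-enoate | CC(C)=CC[C@H](C[C@@H](C)CC(=O)OC)c1coc(B2OC(C)(C)C(C)(C)O2)c1
F4 | step 12 | (2-bromo-4-methoxyphenoxy)(tert-butyl)dimethylsilane | COc1ccc(O[Si](C)(C)C(C)(C)C)c(Br)c1
F5 | step 6 | methyl (3R,5E)-7-[methoxy(methyl)amino]-3-methyl-7-oxohept-5-enoate | CON(C)C(=O)/C=C/C[C@@H](C)CC(=O)OC
F6 | step 6 | methyl (3R,5S)-5-[5-(1,3-dioxolan-2-yl)furan-3-yl]-7-[methoxy(methyl)amino]-3-methyl-7-oxoheptanoate | CON(C)C(=O)C[C@H](C[C@@H](C)CC(=O)OC)c1coc(C2OCCO2)c1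
F0 | step 14 | none | none
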